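The epsilon run topped out near 39.8% between 2.50 h and 5.00 h, then sank. I had to decide when to stop the next flask, which charges half the substrate at the same loading of enzyme.

- epsilon: substrate 0.36 M (fed, over 15 min); enzyme 0.01 mol%; added ligand 74 µM; run made earlier; the fed solution adds 0.50 times the starting volume
- flask: substrate 0.18 M (fed, over 15 min); enzyme 0.01 mol%; added ligand 74 µM; time 3.0 d; the fed solution adds 0.50 times the starting volume

- epsilon (time / h: target / %): 2.50: 39.5; 5.00: 39.8; 8.00: 33.7; 10.0: 32.3; 12.0: 30.4; 15.0: 26.3

(each reading ± 1 percentage point)

- time, not beyond 3.0 d, at which the flask holds most target
- the amount of target, in percent of the substrate charged, at that time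

- charges are per starting volume, the dose included; the dosed solution carries all of it
- the numbers in the tables scatter with a standard deviation of 1 percentage point
- no earlier run changes the charge of enzyme; that part of a forecast is a guess

I took the enzyme step as a fast pre-equilibrium, with substrate and target standing in a fixed ratio, and read the slow fall as a second-order loss between the two. That order was my assumption, not a reading. With y the target as a fraction of the substrate charged and c the charge, 1/y then climbs in a straight line against c·t. From the last stretch of epsilon:

β = (1/y_late − 1/y_early) / (c·Δt) = 0.358 /M/h

I carried this slope β, the loss constant per unit of charge, forward. At equal loading the enzyme scales with c too, so I expected the flask to repeat epsilon on a clock running half as fast, though the added ligand stays at 74 µM and puts that at risk: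

best time between 5.00 h and 10.0 h, at about the height read in epsilon

y at 3.0 d: 1/y = 1/y_late + β·(c·t − c_ε·t_ε), so y = 15.4%

So I kept the recipe and chose to stop inside that window, not at 3.0 d.

The forecast gave 41% at 0.28 d, reasoning that if both steps are enzyme-driven, “everything runs about twice as slowly”.

The flask gave 41.2% at 0.225 d, inside my window, and 16.4% at 3.00 d against my 15.4%.

    substrate + target → side product (k = 0.00751 /M/min)
    starting complex ⇌ enzyme + target (K = 0.369 M, k = 438 /min)
    substrate + enzyme ⇌ starting complex (K = 2.50 /M, k = 4890 /M/min)
    enzyme + added ligand ⇌ idle complex, settled at all times (K = 20400 /M)

The neighbouring flask charges 0.004 mol% of enzyme in place of 0.01 mol%. My β of 0.358 /M/h holds no enzyme term, so my reckoning gives that flask 15.4% at the end as well. The neighbour's best came to 35.7%, and at 3.00 d it held 16.6% of target.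

(Readings and results are simulated from invented constants, and the scatter is random.)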